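The numbers are made up; the run is a simulation.

I started from the amounts: 0.017 M of solid substrate, none of it dissolved, and no coupling partner in solution, which the gas feeds towards a saturation of 4.1 mM.

solid substrate 0.017 M; gas 4.1 mM (held); time 10 d

    solid substrate ⇌ dissolved substrate, rate k1*(cs1 - [dissolved substrate]) while solid is left; crystals form when [dissolved substrate] > cs1 (cs1 = 1.9 mM, k1 = 1.70 h⁻¹)
    dissolved substrate + coupling partner → target (k2 = 10.4 M⁻¹ h⁻¹)
    dissolved substrate + target → side product (k3 = 1.34 M⁻¹ h⁻¹)
    solid product ⇌ target, rate k4*(cs4 - [target]) while solid is left; crystals form when [target] > cs4 (cs4 = 2.6 mM, k4 = 4.05 h⁻¹)
    2 coupling partner → self-condensation product (k5 = 10.1 M⁻¹ h⁻¹)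
    gas ⇌ coupling partner, rate k6*(csat - [coupling partner]) (k6 = 0.0506 h⁻¹, csat = 4.1 mM)

- Wednesday's: doubling the dissolution coefficient of step 4, all else as stated
- Friday's: doubling the solubility in step 1, all else as stated
- Saturday's: doubling the saturation concentration of gas, all else as stated
- Sunday's: doubling the dissolution coefficient of step 1, all else as stated

- percent here means solid substrate units held: one side product counts as two
- what is said of target includes solid product
- for a step with 2 of a species take k times the square, and two of it per event
- solid substrate, solid product is a solid; its amount is given per volume of the solution
- at the start none of coupling partner is dissolved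
- at the start none of the solid substrate is in solution
- dissolved substrate means what is dissolved; the solid is not counted in it
- run time (flask): 10 d

- how much target and solid product together there is at 10 d, in percent of the solid substrate charged
- concentration of dissolved substrate in solution at 25 h, in percent of saturation
- the change that raises the amount of target and solid product together at 10 d, in percent of the solid substrate charged most ("none" if none brings more than 2 percentage points) (Wednesday's / Friday's / Saturday's / Sunday's / none)
- amount of target and solid product together at 10 d, in percent of the solid substrate charged, after Sunday's

My first estimate put the coupling partner at saturation and the dissolved substrate at 1.9 mM, which made target at 0.0810 mM h⁻¹, or 114% of the charge by 10 d. But that is more than was charged, and at saturation the self-condensation half-life of 12.1 h is shorter than the transfer time of 19.8 h.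

So I set transfer from the gas equal to self-condensation plus coupling. That quadratic gave a coupling partner level B of 1.91 mM, approached with a relaxation time constant of about 6.79 h. Target then formed at 0.0377 mM h⁻¹.

Was the dissolved substrate really at solubility? Dissolution takes 0.588 h, far faster than coupling uses it, so the gap was 1.17% and saturation about 98.8%.

The objection that remained was the side step. Dissolved target reaches its solubility 2.6 mM after about 69.0 h, so I took it there, which gave a selectivity factor S of 5.69 coupling events per side event. The net target output, meaning target made with B in balance less what the side step destroys, was 0.0310 mM h⁻¹. It contains no charge. By 10 d it gave 43.8%, and the substrate used plus dissolved came to 73.7%, below the charge.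

Saturday's gave 0.0549 mM h⁻¹, and Friday's gave 0.0529 mM h⁻¹. Carried at these rates to 10 d, substrate used plus dissolved came to 134% of the charge for Friday's and 107% for Saturday's, so both overshot the charge, Friday's by more, and I chose Saturday's. Sunday's narrows the gap to 0.585%, which I put at 0.26 percentage points, or 44.1%.

The forecast gave 43.3% (42% to 44.5%), a little below my figure, with 98.8%, Saturday's and 43.5%, on the ground that “Supply of coupling partner and the dissolved substrate level are what limit the rate”.

The simulation gave 43.3%, 98.8%, Saturday's with a gain of 31 points against 23 points for Friday's, and 43.5%. In this flask the solid substrate was down to 85.3% after 1.00 d, with coupling partner at 0.00183 M. Coupling then ran with solid substrate present, 30.6% at 10.0 d, and coupling partner at 0.00191 M, while solid product stood at 6.33% after 5.00 d. Target read between those times rose at 0.0307 mM h⁻¹, against 0.0310 mM h⁻¹. In the neighbour flask with 0.043 M of solid substrate, the same output gives 17.3%, and that flask held 17.1%.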